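**What remains.** What remains of X after its early peak is what I am asked for: the violet run reads 50.9 % at 0.333 min, but 31.4 % at 2.50 min.

in all of them: D 0.80 M

| run | Q | remark | time |
|---|---|---|---|
| violet | 0.24 M | run made earlier |  |
| amber | 0.16 M | run made earlier |  |
| green | 0.36 M | run made earlier |  |
| Friday's | 0.240 M | a single well-mixed tank run continuously and read at steady state, 4.0 min in it on average |  |
| Sunday's | 0.240 M | a closed flask charged with all of it at once and left for 4.0 min | 4.0 min |
| Saturday's | 0.240 M | a tube with plug flow, the mixed feed as stated, residence time 4.0 min | 4.0 min |
| Monday's | 0.240 M | a single well-mixed tank run continuously and read at steady state, 40.0 min in it on average |  |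

| run | time / min | X / % |
|---|---|---|
| violet | 0.167 | 44.6 |
| violet | 0.333 | 50.9 |
| violet | 0.667 | 46.1 |
| violet | 1.00 | 43.4 |
| violet | 1.33 | 40.1 |
| violet | 2.00 | 36.0 |
| violet | 2.50 | 31.4 |
| amber | 0.667 | 47.8 |
| amber | 1.33 | 43.3 |
| amber | 2.00 | 36.5 |
| amber | 3.00 | 30.4 |
| amber | 4.00 | 26.0 |
| amber | 5.00 | 23.9 |
| green | 0.667 | 45.4 |
| green | 1.33 | 40.0 |
| green | 2.00 | 34.7 |
| green | 3.00 | 29.5 |
| green | 4.00 | 24.3 |
| green | 5.00 | 21.0 |

(scatter of a reading: 1 percentage point)

* the set-up with the highest amount of X at the outlet or at the end, in percent of the D put in ("none" if the first two lie within 2 percentage points) (Friday's / Sunday's / Saturday's / Monday's / none)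
* amount of X at the outlet or at the end, in percent of the D put in, Friday's
* amount of X at the outlet or at the end, in percent of the D put in, Sunday's
* amount of X at the outlet or at the end, in percent of the D put in, Saturday's
* amount of X at the outlet or at the end, in percent of the D put in, Monday's

- the stated concentrations are those of everything mixed, before any reaction; amounts are the same in each set-up
- the numbers in the tables scatter with a standard deviation of 1 percentage point
- the earlier runs were made in a closed, stirred flask

**Fade constant.** The loss reads as second order in X: its rate goes with the square of X, so one over the X fraction of the D charged climbs in a straight line with time. In the violet run it climbs at 0.554 min⁻¹; this climb is my fade constant. Run back to zero time, the line starts at an X fraction of 55.6 %.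

**Q charge.** By hand, I expect more Q to cost some X. From the amber run to the green run, the last reading falls by 2.9 percentage points, against a scatter of 1 point. Their fade constants, 0.483 min⁻¹ and 0.591 min⁻¹, lie on either side of the violet value, so I carry that value.

**Vessel.** Sunday's flask and Saturday's tube both age X for 4.0 min, so the line gives 24.9 % for each. In Friday's tank, the start fraction minus the outlet fraction equals the fade constant times the stay times the outlet fraction squared. That gives 32.4 %, more than Sunday's flask, since in this reckoning the loss in Friday's tank runs at the outlet fraction, below the start.

**Longer stay.** Monday's tank has ten times that stay, and the same balance gives 13.7 %.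

**The forecast.** It names Friday's, with 32 % for Friday's, 25 % for Sunday's, 25 % for Saturday's and 13.5 % for Monday's: “Friday's is best, because the tank holds X low, which slows a second-order loss.”

**The flask.** Friday's leads: 30.5 % there, 25.4 % on Sunday's, 25.4 % on Saturday's and 11.3 % on Monday's. Friday's lead over Sunday's is 5.1 points, against a margin of 2 points.

    D → J (k = 1.80 s⁻¹)
    J ⇌ X (K = 11.0, k = 0.110 s⁻¹)
    J ⇌ L (K = 54.0, k = 0.0620 s⁻¹)
    D + Q → Z (k = 0.410 M⁻¹ s⁻¹)
    J → E (k = 0.0160 s⁻¹)

**Fade again.** Put through the same balance, Friday's outlet gives a fade constant of 0.674 min⁻¹, above the violet value. Monday's outlet gives 0.873 min⁻¹, higher again, so from Friday's tank to Monday's the loss outruns the square of X. The main reason for Monday's low X is the backward run from X to J: with that run taken away, X at the outlet of Monday's tank stands at 73.5 % of the D put in instead of 11.3 %.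

(The earlier runs and the new flask are simulated on assumed constants.)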